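## Retrosynthetic overview

- The oxirane is closed last, by inverting 3-exo-tet displacement of a secondary mesylate by the neighbouring tertiary hydroxyl; the linoleate goes on just before, by primary-selective acylation of an indole tetraol.
- The indole tetraol comes from a Fischer indolization: the [3,3]-sigmatropic shift of an ene-hydrazine forms the C3–C3a bond and the pyrrole ring, with both stereocentres already in place.
- Aryl fragment (N-aryl benzophenone hydrazone): 1-bromo-3-iodobenzene plus methyl (S)-glycidate, then MeMgBr, then Pd N-arylation; the carbinol centre that becomes the epoxide is bought.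
- Aldehyde fragment (γ-hydroxy aldehyde): the L-glutamic-acid-derived (S)-trityloxymethyl butyrolactone directs a trans α-hydroxymethylation; MeMgBr opens the lactone, and periodate then excises the controlling carbon.
- Ring order: benzene ring bought, pyrrole ring formed in the Fischer step, oxirane formed last.

Assumption: the glutamic-acid-derived trityl lactone, methyl (S)-glycidate and linoleoyl chloride are taken as catalogue materials.

## Route

Step 1
Reactants: 1 1-bromo-3-iodobenzene; 2 methyl (2S)-oxirane-2-carboxylate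
Product: 4 methyl (2S)-3-(3-bromophenyl)-2-hydroxypropanoate, via (3-bromophenyl)magnesium chloride 3 (not isolated)
Conditions: iPrMgCl·LiCl, THF, −20 °C; then CuBr·SMe2 (10 mol%), 2, −40 → −20 °C
Reagents that add atoms: none
Why: Iodine–magnesium exchange leaves the bromide alone, and the copper-catalysed SN2 epoxide opening by the aryl Grignard reagent occurs at the unsubstituted CH2, so the bought (S) centre is carried over untouched.

Step 2
Reactants: 4 methyl (2S)-3-(3-bromophenyl)-2-hydroxypropanoate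
Product: 5 (2S)-1-(3-bromophenyl)-3-methylbutane-2,3-diol
Conditions: MeMgBr (4 equiv), THF, 0 °C → rt
Reagents that add atoms: methylmagnesium bromide (C[Mg]Br)
Why: Double Grignard addition to the ester gives the tertiary carbinol; the aryl bromide and the carbinol stereocentre are not touched.

Step 3
Reactants: 5 (2S)-1-(3-bromophenyl)-3-methylbutane-2,3-diol; 6 benzophenone hydrazone
Product: 7 (2S)-1-{3-[2-(diphenylmethylidene)hydrazinyl]phenyl}-3-methylbutane-2,3-diol
Conditions: Pd(OAc)2 (2 mol%), Xantphos (3 mol%), Cs2CO3, toluene, 100 °C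
Reagents that add atoms: none
Why: Buchwald–Hartwig N-arylation of the hydrazone NH2 gives a stable, masked arylhydrazine, and the weak carbonate base tolerates the free diol.

Step 4
Reactants: 8 (5S)-5-[(trityloxy)methyl]dihydrofuran-2(3H)-one
Product: 10 (3S,5S)-3-(hydroxymethyl)-5-[(trityloxy)methyl]dihydrofuran-2(3H)-one, via lactone lithium enolate 9 (not isolated)
Conditions: LiN(iPr)2, THF, −78 °C; CH2O gas (cracked paraformaldehyde), −78 → −40 °C; AcOH quench
Reagents that add atoms: formaldehyde (C=O)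
Why: Aldol-type α-hydroxymethylation of the lactone enolate occurs anti to the bulky trityloxymethyl group, so the bought C5 centre sets the new C3 centre trans (3S).

Step 5
Reactants: 10 (3S,5S)-3-(hydroxymethyl)-5-[(trityloxy)methyl]dihydrofuran-2(3H)-one
Product: 11 (2S,4S)-4-(hydroxymethyl)-5-methyl-1-(trityloxy)hexane-2,5-diol
Conditions: MeMgBr (5 equiv), THF, 0 °C → rt
Reagents that add atoms: methylmagnesium bromide (C[Mg]Br)
Why: Double Grignard addition opens the lactone to the tertiary carbinol; any enolized material stays as enolate until quench, so the product keeps its configuration.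

Step 6
Reactants: 11 (2S,4S)-4-(hydroxymethyl)-5-methyl-1-(trityloxy)hexane-2,5-diol
Product: 13 (3S)-4-hydroxy-3-(hydroxymethyl)-4-methylpentanal, via detritylated tetraol 12 (not isolated)
Conditions: 80% aq. AcOH, 40 °C; then H2O, NaIO4, 0 °C
Reagents that add atoms: none
Why: Acidic detritylation frees the terminal 1,2-diol, and Malaprade periodate cleavage removes the controlling carbinol carbon as formaldehyde; the remaining centre is β to the aldehyde (obtained as its lactol) and cannot epimerize.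

Step 7
Reactants: 7 (2S)-1-{3-[2-(diphenylmethylidene)hydrazinyl]phenyl}-3-methylbutane-2,3-diol; 13 (3S)-4-hydroxy-3-(hydroxymethyl)-4-methylpentanal
Product: 16 (2S)-2-{6-[(2S)-2,3-dihydroxy-3-methylbutyl]-1H-indol-3-yl}-3-methylbutane-1,3-diol, via free arylhydrazine 14 (not isolated), via aldehyde arylhydrazone 15 (not isolated)
Conditions: TsOH·H2O (2 equiv), EtOH/H2O (9:1), 75 °C
Reagents that add atoms: none
Why: In this Fischer indole synthesis, acid exchanges benzophenone for the aldehyde and the ene-hydrazine undergoes the [3,3]-sigmatropic shift, then cyclizes and loses ammonia; closure para to the side chain avoids a peri clash with the branched C3 substituent, and neither stereocentre is involved.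

Step 8
Reactants: 16 (2S)-2-{6-[(2S)-2,3-dihydroxy-3-methylbutyl]-1H-indol-3-yl}-3-methylbutane-1,3-diol; 17 (9Z,12Z)-octadeca-9,12-dienoyl chloride
Product: 18 (2S)-2-{6-[(2S)-2,3-dihydroxy-3-methylbutyl]-1H-indol-3-yl}-3-hydroxy-3-methylbutyl (9Z,12Z)-octadeca-9,12-dienoate
Conditions: 17 (1.05 equiv), 2,4,6-collidine, CH2Cl2/THF, −78 → −40 °C
Reagents that add atoms: none
Why: Kinetically controlled acylation with a hindered base at low temperature takes the primary hydroxyl over the hindered secondary one; the tertiary alcohols and the indole NH do not react.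

Step 9
Reactants: 18 (2S)-2-{6-[(2S)-2,3-dihydroxy-3-methylbutyl]-1H-indol-3-yl}-3-hydroxy-3-methylbutyl (9Z,12Z)-octadeca-9,12-dienoate
Product: 20 (2S)-2-(6-{[(2R)-3,3-dimethyloxiran-2-yl]methyl}-1H-indol-3-yl)-3-hydroxy-3-methylbutyl (9Z,12Z)-octadeca-9,12-dienoate, via secondary mesylate 19 (not isolated)
Conditions: MsCl (1.1 equiv), Et3N, CH2Cl2, −20 °C; then DBU, rt
Reagents that add atoms: none
Why: Only the secondary hydroxyl is sulfonylated, and the intramolecular Williamson closure by the tertiary hydroxyl inverts that carbon, turning the bought (S) carbinol into the (R) epoxide without a nucleophilic base that would attack the ester.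

## Compound list

1 | 1-bromo-3-iodobenzene | Brc1cccc(I)c1 | starting material
2 | methyl (2S)-oxirane-2-carboxylate | COC(=O)[C@@H]1CO1 | starting material
3 | (3-bromophenyl)magnesium chloride | Cl[Mg]c1cccc(Br)c1 | intermediate
4 | methyl (2S)-3-(3-bromophenyl)-2-hydroxypropanoate | COC(=O)[C@@H](O)Cc1cccc(Br)c1 | intermediate
5 | (2S)-1-(3-bromophenyl)-3-methylbutane-2,3-diol | CC(C)(O)[C@@H](O)Cc1cccc(Br)c1 | intermediate
6 | benzophenone hydrazone | NN=C(c1ccccc1)c1ccccc1 | starting material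
7 | (2S)-1-{3-[2-(diphenylmethylidene)hydrazinyl]phenyl}-3-methylbutane-2,3-diol | CC(C)(O)[C@@H](O)Cc1cccc(NN=C(c2ccccc2)c2ccccc2)c1 | intermediate
8 | (5S)-5-[(trityloxy)methyl]dihydrofuran-2(3H)-one | O=C1CC[C@@H](COC(c2ccccc2)(c2ccccc2)c2ccccc2)O1 | starting material
9 | lithium (5S)-5-[(trityloxy)methyl]-4,5-dihydrofuran-2-olate | [Li]OC1=CC[C@@H](COC(c2ccccc2)(c2ccccc2)c2ccccc2)O1 | intermediate
10 | (3S,5S)-3-(hydroxymethyl)-5-[(trityloxy)methyl]dihydrofuran-2(3H)-one | O=C1[C@H](CO)C[C@@H](COC(c2ccccc2)(c2ccccc2)c2ccccc2)O1 | intermediate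
11 | (2S,4S)-4-(hydroxymethyl)-5-methyl-1-(trityloxy)hexane-2,5-diol | CC(C)(O)[C@H](CO)C[C@H](O)COC(c1ccccc1)(c1ccccc1)c1ccccc1 | intermediate
12 | (2S,4S)-4-(hydroxymethyl)-5-methylhexane-1,2,5-triol | CC(C)(O)[C@H](CO)C[C@H](O)CO | intermediate
13 | (3S)-4-hydroxy-3-(hydroxymethyl)-4-methylpentanal (handled as its lactol mixture) | CC(C)(O)[C@H](CO)CC=O | intermediate
14 | (2S)-1-(3-hydrazinylphenyl)-3-methylbutane-2,3-diol | CC(C)(O)[C@@H](O)Cc1cccc(NN)c1 | intermediate
15 | (E)-N-{3-[(2S)-2,3-dihydroxy-3-methylbutyl]phenyl}hydrazone of (3S)-4-hydroxy-3-(hydroxymethyl)-4-methylpentanal | CC(C)(O)[C@@H](O)Cc1cccc(N/N=C/C[C@@H](CO)C(C)(C)O)c1 | intermediate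
16 | (2S)-2-{6-[(2S)-2,3-dihydroxy-3-methylbutyl]-1H-indol-3-yl}-3-methylbutane-1,3-diol | CC(C)(O)[C@@H](O)Cc1ccc2c(c1)[nH]cc2[C@@H](CO)C(C)(C)O | intermediate
17 | (9Z,12Z)-octadeca-9,12-dienoyl chloride (linoleoyl chloride) | CCCCC/C=C\C/C=C\CCCCCCCC(Cl)=O | starting material
18 | (2S)-2-{6-[(2S)-2,3-dihydroxy-3-methylbutyl]-1H-indol-3-yl}-3-hydroxy-3-methylbutyl (9Z,12Z)-octadeca-9,12-dienoate | CCCCC/C=C\C/C=C\CCCCCCCC(=O)OC[C@H](c1c[nH]c2cc(C[C@H](O)C(C)(C)O)ccc12)C(C)(C)O | intermediate
19 | (2S)-3-hydroxy-2-{6-[(2S)-3-hydroxy-3-methyl-2-(methylsulfonyloxy)butyl]-1H-indol-3-yl}-3-methylbutyl (9Z,12Z)-octadeca-9,12-dienoate | CCCCC/C=C\C/C=C\CCCCCCCC(=O)OC[C@H](c1c[nH]c2cc(C[C@H](OS(C)(=O)=O)C(C)(C)O)ccc12)C(C)(C)O | intermediate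
20 | (2S)-2-(6-{[(2R)-3,3-dimethyloxiran-2-yl]methyl}-1H-indol-3-yl)-3-hydroxy-3-methylbutyl (9Z,12Z)-octadeca-9,12-dienoate | CCCCC/C=C\C/C=C\CCCCCCCC(=O)OC[C@H](c1c[nH]c2cc(C[C@H]3OC3(C)C)ccc12)C(C)(C)O | target

## Step count and risks

Total step count: 9. Longest linear sequence: 6 (steps 1, 2, 3, 7, 8, 9 or steps 4, 5, 6, 7, 8, 9).

**Step 7 (Fischer indolization).** A meta-substituted arylhydrazine can also close at the carbon between nitrogen and the side chain, giving the 4-substituted indole, and the tertiary carbinols are exposed to warm acid. The fallback keeps the same [3,3] step but blocks the unwanted ortho carbon with chlorine. It sets out from 2 (6 and 13 are used as before) and starts with commercial 1,3-dibromo-2-chlorobenzene (Clc1c(Br)cccc1Br). Mono bromine–magnesium exchange with iPrMgCl·LiCl gives (3-bromo-2-chlorophenyl)magnesium chloride F1. F1 opens 2 under CuBr·SMe2 catalysis to methyl (2S)-3-(3-bromo-2-chlorophenyl)-2-hydroxypropanoate F2, and MeMgBr converts it to (2S)-1-(3-bromo-2-chlorophenyl)-3-methylbutane-2,3-diol F3. Pd(OAc)2/Xantphos coupling with 6 (the bromide reacts, the chloride stays) gives (2S)-1-{2-chloro-3-[2-(diphenylmethylidene)hydrazinyl]phenyl}-3-methylbutane-2,3-diol F4. With 13 and TsOH·H2O this passes through (2S)-1-(2-chloro-3-hydrazinylphenyl)-3-methylbutane-2,3-diol F5 and its hydrazone of 13 F6, and can rearrange only onto the single free ortho carbon. The product is (2S)-2-{7-chloro-6-[(2S)-2,3-dihydroxy-3-methylbutyl]-1H-indol-3-yl}-3-methylbutane-1,3-diol F7. Hydrogenolysis of the carbon–chlorine bond (H2, Pd/C, Et3N, MeOH) comes back to the route at 16.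

**Step 8 (primary-selective acylation).** The acid chloride may also take the secondary hydroxyl or over-acylate. The fallback changes the order of events so that the ester is made when only one acylable hydroxyl is left; it sets out from 16 and comes back at 20.
- TBSCl/imidazole (DMF, 0 °C), which is far more primary-selective than an acyl chloride, gives (2S)-1-{3-[(2S)-1-{[tert-butyl(dimethyl)silyl]oxy}-3-hydroxy-3-methylbutan-2-yl]-1H-indol-6-yl}-3-methylbutane-2,3-diol F8.
- MsCl/Et3N gives the secondary mesylate of that silyl ether F9, which K2CO3/MeOH (no ester present) closes to the (2R)-epoxide silyl ether F10.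
- TBAF frees (2S)-2-(6-{[(2R)-3,3-dimethyloxiran-2-yl]methyl}-1H-indol-3-yl)-3-methylbutane-1,3-diol F11.
- Acylation of F11 with 17 (Et3N, cat. DMAP, CH2Cl2, 0 °C) gives 20 directly.

**Step 9 (epoxide closure next to the ester).** DBU may close the hydroxy mesylate only slowly, while stronger or nucleophilic bases threaten the linoleate. The fallback replaces sulfonate activation and base by a neutral redox cyclodehydration. It sets out from 18: PPh3/DIAD in toluene at 60 °C activates the less hindered secondary hydroxyl as an oxyphosphonium, and the tertiary hydroxyl displaces it with the same inversion. It comes back at 20 without any new isolable compound.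

## Further compounds

F1 | step 7 | (3-bromo-2-chlorophenyl)magnesium chloride | Cl[Mg]c1cccc(Br)c1Cl
F2 | step 7 | methyl (2S)-3-(3-bromo-2-chlorophenyl)-2-hydroxypropanoate | COC(=O)[C@@H](O)Cc1cccc(Br)c1Cl
F3 | step 7 | (2S)-1-(3-bromo-2-chlorophenyl)-3-methylbutane-2,3-diol | CC(C)(O)[C@@H](O)Cc1cccc(Br)c1Cl
F4 | step 7 | (2S)-1-{2-chloro-3-[2-(diphenylmethylidene)hydrazinyl]phenyl}-3-methylbutane-2,3-diol | CC(C)(O)[C@@H](O)Cc1cccc(NN=C(c2ccccc2)c2ccccc2)c1Cl
F5 | step 7 | (2S)-1-(2-chloro-3-hydrazinylphenyl)-3-methylbutane-2,3-diol | CC(C)(O)[C@@H](O)Cc1cccc(NN)c1Cl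
F6 | step 7 | (E)-N-{2-chloro-3-[(2S)-2,3-dihydroxy-3-methylbutyl]phenyl}hydrazone of (3S)-4-hydroxy-3-(hydroxymethyl)-4-methylpentanal | CC(C)(O)[C@@H](O)Cc1cccc(N/N=C/C[C@@H](CO)C(C)(C)O)c1Cl
F7 | step 7 | (2S)-2-{7-chloro-6-[(2S)-2,3-dihydroxy-3-methylbutyl]-1H-indol-3-yl}-3-methylbutane-1,3-diol | CC(C)(O)[C@@H](O)Cc1ccc2c(c1Cl)[nH]cc2[C@@H](CO)C(C)(C)O
F8 | step 8 | (2S)-1-{3-[(2S)-1-{[tert-butyl(dimethyl)silyl]oxy}-3-hydroxy-3-methylbutan-2-yl]-1H-indol-6-yl}-3-methylbutane-2,3-diol | CC(C)(O)[C@@H](O)Cc1ccc2c(c1)[nH]cc2[C@@H](CO[Si](C)(C)C(C)(C)C)C(C)(C)O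
F9 | step 8 | (2S)-1-{3-[(2S)-1-{[tert-butyl(dimethyl)silyl]oxy}-3-hydroxy-3-methylbutan-2-yl]-1H-indol-6-yl}-3-hydroxy-3-methylbutan-2-yl methanesulfonate | CC(C)(O)[C@@H](OS(C)(=O)=O)Cc1ccc2c(c1)[nH]cc2[C@@H](CO[Si](C)(C)C(C)(C)C)C(C)(C)O
F10 | step 8 | (3S)-4-{[tert-butyl(dimethyl)silyl]oxy}-3-(6-{[(2R)-3,3-dimethyloxiran-2-yl]methyl}-1H-indol-3-yl)-2-methylbutan-2-ol | CC1(C)O[C@@H]1Cc1ccc2c(c1)[nH]cc2[C@@H](CO[Si](C)(C)C(C)(C)C)C(C)(C)O
F11 | step 8 | (2S)-2-(6-{[(2R)-3,3-dimethyloxiran-2-yl]methyl}-1H-indol-3-yl)-3-methylbutane-1,3-diol | CC1(C)O[C@@H]1Cc1ccc2c(c1)[nH]cc2[C@@H](CO)C(C)(C)O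
F0 | step 9 | none | none
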